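**Plan** (flavanone numbering: O1, C2, C3, C4, C4a, C5–C8, C8a; ring B primed)
1. Retrosynthetic cuts, in order: the C3–OH bond; the aryl ether bond O1–C8a of ring C; the C2–O bond (via C2–B); the C2=C3 enone bond of a chalcone; last the three aryl–prenyl bonds (C6, C8, C3').
2. Forward: ring A ketone 4 (F on C8a, prenyl on C6 and C8, MOM on O7) and ring B aldehyde 7 are made by iodination and Stille prenylation and joined to chalcone 8. Conjugate borylation–oxidation gives the C2 carbinol, ring C is closed, C3 is hydroxylated, and the MOM groups are removed.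
3. Enabling feature: in ring A, C8a is ortho to C4a, which carries the C4 carbonyl, and meta to O7. A fluoride on C8a is therefore activated for addition–elimination by the C2 alkoxide (six-membered ring C), and the O7 donor cannot conjugate with the charge that develops on C4a, C6 and C8.
4. Stereochemistry: C2 by reagent control (chiral bisphosphine–copper boryl addition, C–B oxidation with retention); it is untouched in the ring closure because no bond to C2 is broken. C3 by substrate control (oxidant enters trans to the C2 aryl group).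

Key step: step 8

Assumption: the sense of induction of the copper–Josiphos catalyst in step 7 is taken from the parent chalcone series; the ligand antipode that gives the (S)-carbinol is used and the assignment would have to be verified on this substrate.

Step 1
Reactants: 1 1-(2-fluoro-4-hydroxyphenyl)ethan-1-one
Product: 2 1-(2-fluoro-4-hydroxy-3,5-diiodophenyl)ethan-1-one
Conditions: NIS (2.2 equiv), TsOH·H2O (10 mol %), MeCN, 0 °C to rt
Reagents that add atoms: N-iodosuccinimide, O=C1CCC(=O)N1I
Why: Electrophilic aromatic iodination, in which the phenol directs to its two ortho positions, which are also meta to the acetyl group and ortho/para to fluorine, so no other ring position competes.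

Step 2
Reactants: 2 1-(2-fluoro-4-hydroxy-3,5-diiodophenyl)ethan-1-one
Product: 3 1-[2-fluoro-3,5-diiodo-4-(methoxymethoxy)phenyl]ethan-1-one
Conditions: MOMCl, i-Pr2NEt, CH2Cl2, 0 °C to rt
Reagents that add atoms: chloromethyl methyl ether, COCCl
Why: O-alkylation of the acidic phenol to a MOM acetal, which keeps O7 from becoming a deactivating phenoxide in the later SNAr step and is stable to the basic steps that follow.

Step 3
Reactants: 3 1-[2-fluoro-3,5-diiodo-4-(methoxymethoxy)phenyl]ethan-1-one
Product: 4 1-[2-fluoro-4-(methoxymethoxy)-3,5-bis(3-methylbut-2-en-1-yl)phenyl]ethan-1-one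
Conditions: tributyl(3-methylbut-2-en-1-yl)stannane (2.6 equiv), Pd(PPh3)4 (10 mol %), DMF, 90 °C
Reagents that add atoms: tributyl(3-methylbut-2-en-1-yl)stannane, CC(C)=CC[Sn](CCCC)(CCCC)CCCC
Why: Twofold Stille coupling at the two C–I bonds, in which the prenyl group is expected to be transferred through its unsubstituted terminus (linear prenyl), while the C–F bond and the ketone are inert to zerovalent palladium under these conditions.

Step 4
Reactants: 5 4-hydroxy-3-iodobenzaldehyde
Product: 6 3-iodo-4-(methoxymethoxy)benzaldehyde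
Conditions: MOMCl, i-Pr2NEt, CH2Cl2, 0 °C to rt
Reagents that add atoms: chloromethyl methyl ether, COCCl
Why: O-alkylation of the phenol to its MOM acetal, needed so that the aldehyde can be used in the basic aldol condensation and the later enolate chemistry.

Step 5
Reactants: 6 3-iodo-4-(methoxymethoxy)benzaldehyde
Product: 7 4-(methoxymethoxy)-3-(3-methylbut-2-en-1-yl)benzaldehyde
Conditions: tributyl(3-methylbut-2-en-1-yl)stannane (1.3 equiv), Pd(PPh3)4 (5 mol %), DMF, 90 °C
Reagents that add atoms: tributyl(3-methylbut-2-en-1-yl)stannane, CC(C)=CC[Sn](CCCC)(CCCC)CCCC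
Why: Stille coupling of the aryl iodide with the prenyl stannane, which tolerates the free aldehyde and places the prenyl group at C3'.

Step 6
Reactants: 4 1-[2-fluoro-4-(methoxymethoxy)-3,5-bis(3-methylbut-2-en-1-yl)phenyl]ethan-1-one; 7 4-(methoxymethoxy)-3-(3-methylbut-2-en-1-yl)benzaldehyde
Product: 8 (2E)-1-[2-fluoro-4-(methoxymethoxy)-3,5-bis(3-methylbut-2-en-1-yl)phenyl]-3-[4-(methoxymethoxy)-3-(3-methylbut-2-en-1-yl)phenyl]prop-2-en-1-one
Conditions: KOH (3 equiv), EtOH–THF, 0 °C to rt
Reagents that add atoms: none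
Why: Claisen–Schmidt aldol condensation, whose base-mediated dehydration gives the E enone, while intermolecular displacement of the hindered fluoride by hydroxide or ethoxide should be slow at room temperature.

Step 7
Reactants: 8 (2E)-1-[2-fluoro-4-(methoxymethoxy)-3,5-bis(3-methylbut-2-en-1-yl)phenyl]-3-[4-(methoxymethoxy)-3-(3-methylbut-2-en-1-yl)phenyl]prop-2-en-1-one
Product: 10 (3S)-1-[2-fluoro-4-(methoxymethoxy)-3,5-bis(3-methylbut-2-en-1-yl)phenyl]-3-hydroxy-3-[4-(methoxymethoxy)-3-(3-methylbut-2-en-1-yl)phenyl]propan-1-one, via beta-boryl ketone 9 (not isolated)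
Conditions: CuCl (3 mol %), NaOt-Bu (6 mol %), 1-[2-(diphenylphosphino)ferrocenyl]ethyldicyclohexylphosphine (Josiphos, antipode chosen for S, 3.3 mol %), B2pin2 (1.1 equiv), MeOH (2 equiv), THF, rt; then NaBO3·4H2O, THF–H2O, rt
Reagents that add atoms: bis(pinacolato)diboron, CC1(C)OB(OC1(C)C)B1OC(C)(C)C(C)(C)O1 (its boron stays only in 9); sodium perborate, [Na+].[Na+].O[B-]1(O)OO[B-](O)(O)OO1 (source of the hydroxyl oxygen of 10)
Why: Copper-catalysed enantioselective conjugate borylation of the aryl enone followed by stereoretentive oxidation of the C–B bond, in which the bisphosphine-bound boryl copper adds to one enone face and so sets C2 by reagent control, while the isolated prenyl olefins, the aryl fluoride and the MOM ethers do not react with the nucleophilic boryl copper species.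

Step 8
Reactants: 10 (3S)-1-[2-fluoro-4-(methoxymethoxy)-3,5-bis(3-methylbut-2-en-1-yl)phenyl]-3-hydroxy-3-[4-(methoxymethoxy)-3-(3-methylbut-2-en-1-yl)phenyl]propan-1-one
Product: 12 (2S)-7-(methoxymethoxy)-2-[4-(methoxymethoxy)-3-(3-methylbut-2-en-1-yl)phenyl]-6,8-bis(3-methylbut-2-en-1-yl)-2,3-dihydro-4H-chromen-4-one, via lithium alkoxide 11 (not isolated)
Conditions: LiN(SiMe3)2 (1.02 equiv), THF, −78 °C; DMPU (4 equiv), −40 to 0 °C; AcOH quench
Reagents that add atoms: none
Why: LiN(SiMe3)2 removes only the O–H proton at −78 °C, and on warming with DMPU the alkoxide oxygen of 11 adds to C8a of ring A and lithium fluoride is expelled (addition–elimination, SNAr), which forms the O1–C8a bond. The closest known reaction type is the intramolecular SNAr O-arylation of ortho-fluoroaryl ketones that is used to close chromone, flavone and xanthone rings. Ring C closes in a 6-exo-trig sense at an aromatic sp2 carbon, the C–F bond that breaks being exocyclic to the new ring. No stereocentre is formed, and C2 keeps its S configuration because the C2–O bond is not broken and C2 carries no acidic hydrogen. The step needs the alkoxide to attack C8a faster than it fragments by retro-aldol cleavage, faster than it is turned into an enolate that eliminates, and faster than it deprotonates the product. This should be secured by the C4 carbonyl ortho to C8a (with the O7 donor only meta to it), by the six-membered transition state, by the use of exactly one equivalent of a lithium base so that only a weakly basic lithium alkoxide is present, and by the low temperature.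

Step 9
Reactants: 12 (2S)-7-(methoxymethoxy)-2-[4-(methoxymethoxy)-3-(3-methylbut-2-en-1-yl)phenyl]-6,8-bis(3-methylbut-2-en-1-yl)-2,3-dihydro-4H-chromen-4-one
Product: 14 (2R,3R)-3-hydroxy-7-(methoxymethoxy)-2-[4-(methoxymethoxy)-3-(3-methylbut-2-en-1-yl)phenyl]-6,8-bis(3-methylbut-2-en-1-yl)-2,3-dihydro-4H-chromen-4-one, via sodium enolate 13 (not isolated)
Conditions: NaN(SiMe3)2 (1.2 equiv), THF, −78 °C; 2-(phenylsulfonyl)-3-phenyloxaziridine (1.5 equiv), −78 °C; AcOH, −78 °C
Reagents that add atoms: 2-(phenylsulfonyl)-3-phenyloxaziridine, O=S(=O)(N1OC1c1ccccc1)c1ccccc1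
Why: Enolate alpha-hydroxylation with an N-sulfonyloxaziridine (Davis oxidation), in which the oxidant should attack C3 of the half-chair enolate on the face opposite the C2 aryl group and so set C3 trans to it by substrate control (2R,3R), while the unactivated prenyl olefins are not epoxidised at −78 °C and the cold acidic quench keeps the enolate from eliminating the ring oxygen.

Step 10
Reactants: 14 (2R,3R)-3-hydroxy-7-(methoxymethoxy)-2-[4-(methoxymethoxy)-3-(3-methylbut-2-en-1-yl)phenyl]-6,8-bis(3-methylbut-2-en-1-yl)-2,3-dihydro-4H-chromen-4-one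
Product: 15 Lespeflorin B3, (2R,3R)-3,7-dihydroxy-2-[4-hydroxy-3-(3-methylbut-2-en-1-yl)phenyl]-6,8-bis(3-methylbut-2-en-1-yl)-2,3-dihydro-4H-chromen-4-one
Conditions: HCl (3 M aq), MeOH, rt to 40 °C
Reagents that add atoms: none
Why: Acid-catalysed acetal exchange with methanol cleaves both aryl MOM ethers, and the mild acid and temperature are chosen so that the ortho-prenylphenols do not cyclise to chromans and the trans alpha-ketol is not epimerised.

**Compound list**
1 | 1-(2-fluoro-4-hydroxyphenyl)ethan-1-one | CC(=O)c1ccc(O)cc1F | starting material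
2 | 1-(2-fluoro-4-hydroxy-3,5-diiodophenyl)ethan-1-one | CC(=O)c1cc(I)c(O)c(I)c1F | intermediate
3 | 1-[2-fluoro-3,5-diiodo-4-(methoxymethoxy)phenyl]ethan-1-one | CC(=O)c1cc(I)c(OCOC)c(I)c1F | intermediate
4 | 1-[2-fluoro-4-(methoxymethoxy)-3,5-bis(3-methylbut-2-en-1-yl)phenyl]ethan-1-one | CC(=O)c1cc(CC=C(C)C)c(OCOC)c(CC=C(C)C)c1F | intermediate
5 | 4-hydroxy-3-iodobenzaldehyde | O=Cc1ccc(O)c(I)c1 | starting material
6 | 3-iodo-4-(methoxymethoxy)benzaldehyde | COCOc1ccc(C=O)cc1I | intermediate
7 | 4-(methoxymethoxy)-3-(3-methylbut-2-en-1-yl)benzaldehyde | COCOc1ccc(C=O)cc1CC=C(C)C | intermediate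
8 | (2E)-1-[2-fluoro-4-(methoxymethoxy)-3,5-bis(3-methylbut-2-en-1-yl)phenyl]-3-[4-(methoxymethoxy)-3-(3-methylbut-2-en-1-yl)phenyl]prop-2-en-1-one | COCOc1ccc(/C=C/C(=O)c2cc(CC=C(C)C)c(OCOC)c(CC=C(C)C)c2F)cc1CC=C(C)C | intermediate
9 | (3S)-1-[2-fluoro-4-(methoxymethoxy)-3,5-bis(3-methylbut-2-en-1-yl)phenyl]-3-[4-(methoxymethoxy)-3-(3-methylbut-2-en-1-yl)phenyl]-3-(4,4,5,5-tetramethyl-1,3,2-dioxaborolan-2-yl)propan-1-one (formed in the flask) | CC(C)=CCc1cc([C@@H](B2OC(C)(C)C(C)(C)O2)CC(=O)c3cc(CC=C(C)C)c(OCOC)c(CC=C(C)C)c3F)ccc1OCOC | intermediate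
10 | (3S)-1-[2-fluoro-4-(methoxymethoxy)-3,5-bis(3-methylbut-2-en-1-yl)phenyl]-3-hydroxy-3-[4-(methoxymethoxy)-3-(3-methylbut-2-en-1-yl)phenyl]propan-1-one | CC(C)=CCc1cc([C@@H](O)CC(=O)c2cc(CC=C(C)C)c(OCOC)c(CC=C(C)C)c2F)ccc1OCOC | intermediate
11 | lithium (1S)-3-[2-fluoro-4-(methoxymethoxy)-3,5-bis(3-methylbut-2-en-1-yl)phenyl]-1-[4-(methoxymethoxy)-3-(3-methylbut-2-en-1-yl)phenyl]-3-oxopropan-1-olate (formed in the flask) | [Li+].CC(C)=CCc1cc([C@@H]([O-])CC(=O)c2cc(CC=C(C)C)c(OCOC)c(CC=C(C)C)c2F)ccc1OCOC | intermediate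
12 | (2S)-7-(methoxymethoxy)-2-[4-(methoxymethoxy)-3-(3-methylbut-2-en-1-yl)phenyl]-6,8-bis(3-methylbut-2-en-1-yl)-2,3-dihydro-4H-chromen-4-one | CC(C)=CCc1cc([C@H]2Oc3c(cc(CC=C(C)C)c(OCOC)c3CC=C(C)C)C(=O)C2)ccc1OCOC | intermediate
13 | sodium (2S)-7-(methoxymethoxy)-2-[4-(methoxymethoxy)-3-(3-methylbut-2-en-1-yl)phenyl]-6,8-bis(3-methylbut-2-en-1-yl)-2H-chromen-4-olate (formed in the flask) | [Na+].CC(C)=CCc1cc([C@H]2Oc3c(cc(CC=C(C)C)c(OCOC)c3CC=C(C)C)C([O-])=C2)ccc1OCOC | intermediate
14 | (2R,3R)-3-hydroxy-7-(methoxymethoxy)-2-[4-(methoxymethoxy)-3-(3-methylbut-2-en-1-yl)phenyl]-6,8-bis(3-methylbut-2-en-1-yl)-2,3-dihydro-4H-chromen-4-one | CC(C)=CCc1cc([C@H]2Oc3c(cc(CC=C(C)C)c(OCOC)c3CC=C(C)C)C(=O)[C@@H]2O)ccc1OCOC | intermediate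
15 | Lespeflorin B3, (2R,3R)-3,7-dihydroxy-2-[4-hydroxy-3-(3-methylbut-2-en-1-yl)phenyl]-6,8-bis(3-methylbut-2-en-1-yl)-2,3-dihydro-4H-chromen-4-one | CC(C)=CCc1cc([C@H]2Oc3c(cc(CC=C(C)C)c(O)c3CC=C(C)C)C(=O)[C@@H]2O)ccc1O | target

**Totals**
Total step count: 10. Longest linear sequence: 8 steps (1, 2, 3, 6, 7, 8, 9, 10).

**Steps most likely to fail**

Step 8 (ring closure). The aldolate 11 may fragment by retro-aldol cleavage or lose water by beta-elimination before it attacks C8a, or the product may be enolised by unreacted alkoxide and ring-open; each of these erodes the C2 configuration or the material balance. The fallback sets out from 4 and comes back at 12, and closes the same bond before any stereocentre exists. Ketone 4 is formylated with ethyl formate and NaH in THF to sodium (1Z)-3-[2-fluoro-4-(methoxymethoxy)-3,5-bis(3-methylbut-2-en-1-yl)phenyl]-3-oxoprop-1-en-1-olate F1. On warming in DMF its enolate oxygen, which cannot fragment, displaces the fluoride and gives 7-(methoxymethoxy)-6,8-bis(3-methylbut-2-en-1-yl)-4H-chromen-4-one F2. In parallel, purchased 4-bromo-2-iodophenol F3 is protected (MOMCl, i-Pr2NEt) as 4-bromo-2-iodo-1-(methoxymethoxy)benzene F4. Stille coupling at the C–I bond with the prenyl stannane gives 4-bromo-1-(methoxymethoxy)-2-(3-methylbut-2-en-1-yl)benzene F5. Bromine–lithium exchange (n-BuLi, THF, −78 °C) and B(Oi-Pr)3 then give [4-(methoxymethoxy)-3-(3-methylbut-2-en-1-yl)phenyl]boronic acid F6. Rhodium-catalysed enantioselective 1,4-addition of F6 to F2 ([Rh(OH)(cod)]2, electron-poor chiral biaryl bisphosphine of the antipode that gives 2S, toluene–water, rt) delivers 12.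

Step 9 (C3 hydroxylation). The sodium enolate 13 may eliminate the ring oxygen (ring opening to the chalcone phenoxide, with loss of the C2 configuration), add to the sulfonimine by-product, or be attacked on the wrong face. The fallback runs from 12 to 14 without a free enolate. Soft enolisation (Me3SiOTf, Et3N, CH2Cl2, 0 °C) gives trimethyl({(2S)-7-(methoxymethoxy)-2-[4-(methoxymethoxy)-3-(3-methylbut-2-en-1-yl)phenyl]-6,8-bis(3-methylbut-2-en-1-yl)-2H-chromen-4-yl}oxy)silane F7. Rubottom oxidation with one equivalent of titrated dimethyldioxirane in acetone at −78 °C relies on the enol ether being far more nucleophilic than the prenyl olefins. It gives, after silyl migration, (2R,3R)-7-(methoxymethoxy)-2-[4-(methoxymethoxy)-3-(3-methylbut-2-en-1-yl)phenyl]-6,8-bis(3-methylbut-2-en-1-yl)-3-[(trimethylsilyl)oxy]-2,3-dihydro-4H-chromen-4-one F8, which is desilylated with citric acid in MeOH to 14.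

Step 7 (C2 stereocentre). Facial selectivity of the boryl-copper addition may be low or reversed on this hindered, ortho-fluorinated enone, and conjugate reduction may compete. The fallback runs from 8 to 10 through an epoxide. Juliá–Colonna epoxidation (the poly-leucine antipode that gives the 2S,3R epoxide, poly-D-leucine by analogy with chalcone itself, urea–H2O2, DBU, THF) is a nucleophilic epoxidation that spares the prenyl olefins. It gives [(2S,3R)-3-[4-(methoxymethoxy)-3-(3-methylbut-2-en-1-yl)phenyl]oxiran-2-yl][2-fluoro-4-(methoxymethoxy)-3,5-bis(3-methylbut-2-en-1-yl)phenyl]methanone F9. SmI2 (THF–MeOH, −90 °C) then cleaves the C–O bond alpha to the ketone and leaves the benzylic C–O bond, which gives 10 with the configuration of the epoxide at C2.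

**Further compounds**
F1 | step 8 | sodium (1Z)-3-[2-fluoro-4-(methoxymethoxy)-3,5-bis(3-methylbut-2-en-1-yl)phenyl]-3-oxoprop-1-en-1-olate | [Na+].[O-]/C=C\C(=O)c1cc(CC=C(C)C)c(OCOC)c(CC=C(C)C)c1F
F2 | step 8 | 7-(methoxymethoxy)-6,8-bis(3-methylbut-2-en-1-yl)-4H-chromen-4-one | O=c1ccoc2c(CC=C(C)C)c(OCOC)c(CC=C(C)C)cc12
F3 | step 8 | 4-bromo-2-iodophenol (purchased) | Oc1ccc(Br)cc1I
F4 | step 8 | 4-bromo-2-iodo-1-(methoxymethoxy)benzene | COCOc1ccc(Br)cc1I
F5 | step 8 | 4-bromo-1-(methoxymethoxy)-2-(3-methylbut-2-en-1-yl)benzene | COCOc1ccc(Br)cc1CC=C(C)C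
F6 | step 8 | [4-(methoxymethoxy)-3-(3-methylbut-2-en-1-yl)phenyl]boronic acid | COCOc1ccc(B(O)O)cc1CC=C(C)C
F7 | step 9 | trimethyl({(2S)-7-(methoxymethoxy)-2-[4-(methoxymethoxy)-3-(3-methylbut-2-en-1-yl)phenyl]-6,8-bis(3-methylbut-2-en-1-yl)-2H-chromen-4-yl}oxy)silane | CC(C)=CCc1cc([C@H]2Oc3c(cc(CC=C(C)C)c(OCOC)c3CC=C(C)C)C(O[Si](C)(C)C)=C2)ccc1OCOC
F8 | step 9 | (2R,3R)-7-(methoxymethoxy)-2-[4-(methoxymethoxy)-3-(3-methylbut-2-en-1-yl)phenyl]-6,8-bis(3-methylbut-2-en-1-yl)-3-[(trimethylsilyl)oxy]-2,3-dihydro-4H-chromen-4-one | CC(C)=CCc1cc([C@H]2Oc3c(cc(CC=C(C)C)c(OCOC)c3CC=C(C)C)C(=O)[C@@H]2O[Si](C)(C)C)ccc1OCOC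
F9 | step 7 | [(2S,3R)-3-[4-(methoxymethoxy)-3-(3-methylbut-2-en-1-yl)phenyl]oxiran-2-yl][2-fluoro-4-(methoxymethoxy)-3,5-bis(3-methylbut-2-en-1-yl)phenyl]methanone | CC(C)=CCc1cc([C@H]2O[C@@H]2C(=O)c3cc(CC=C(C)C)c(OCOC)c(CC=C(C)C)c3F)ccc1OCOC
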